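**Retrosynthetic overview**
1. The last bond made is the C8–O ester. A Yamaguchi coupling joins the ten-membered 8-hydroxy-9-oxo lactone to (2S,3S)-epoxyangelic acid, which comes from angelic acid by reduction, Sharpless epoxidation and oxidation.
2. The ten-membered ring comes from a six-to-ten ring expansion. Reductive (pinacol) C8–C9 closure of a keto aldehyde gives a cis-decalin diolate. Its C4–C9 bond is then cut by Grob fragmentation against a C5 mesylate. This gives C9=O and the 4Z alkene, while the 1(10)Z enone is the old cyclohexenone alkene.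
3. C4–C5 comes from an aldol of the cross-conjugated enolate of 2,6-dimethylcyclohexenone on a cis-lactone aldehyde, with the aldolate trapped as the mesylate.
4. The cis-α-methylene-γ-butyrolactone (C6–C7) comes from indium allylation of (S)-glyceraldehyde acetonide with a Baylis–Hillman bromide. Glycol cleavage then bares C5.
5. Ring order: cyclohexenone (bought, ring B), then lactone, then transient ring A, then the ten-membered ring.

Assumption: the SMILES is taken literally as a 1(10)Z,4Z-diene with a cis-fused 6,7-lactone, 6S,7S,8R, and a 2′S,3′S-epoxyangelate. Germacrane numbering (C1–C15) is used for every carbon that ends up in the target. The CIP letters at C6 and C7 change along the route only because substituent priorities change; no centre is inverted.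

**Step 1**
Reactants: 1 2,2-dimethoxyacetaldehyde; 2 methyl acrylate
Product: 3 methyl 3-hydroxy-4,4-dimethoxy-2-methylidenebutanoate (racemic)
Conditions: DABCO (0.5 equiv), 1,4-dioxane–H2O 1:1, 23 °C, 36 h
Reagents that add atoms: none
Why: Morita–Baylis–Hillman reaction in which the DABCO–acrylate enolate attacks the activated dialkoxy aldehyde (C7–C11 bond), water speeds the proton transfer, and the racemic carbinol centre is erased in step 2.

**Step 2**
Reactants: 3 methyl 3-hydroxy-4,4-dimethoxy-2-methylidenebutanoate
Product: 4 methyl (Z)-2-(bromomethyl)-4,4-dimethoxybut-2-enoate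
Conditions: NBS (1.3 equiv), Me2S (1.4 equiv), CH2Cl2, 0 → 23 °C
Reagents that add atoms: N-bromosuccinimide, O=C1CCC(=O)N1Br
Why: SN2′ bromination of a Baylis–Hillman alcohol under near-neutral, acetal-safe Corey–Kim-type conditions, in which bromide displaces the alkoxysulfonium group at the CH2 terminus and the alkene forms with the acetal carbon trans to the ester (cis to CH2Br).

**Step 3**
Reactants: 4 methyl (Z)-2-(bromomethyl)-4,4-dimethoxybut-2-enoate; 5 (4S)-2,2-dimethyl-1,3-dioxolane-4-carbaldehyde
Product: 7 (4S,5R)-4-(dimethoxymethyl)-5-[(4S)-2,2-dimethyl-1,3-dioxolan-4-yl]-3-methylideneoxolan-2-one (cis lactone), via hydroxy ester 6 (not isolated)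
Conditions: In powder (1.5 equiv), THF–H2O 1:1, 23 °C, 6 h; extract; crude, PPTS (10 mol %), PhMe, 60 °C
Reagents that add atoms: none
Why: Barbier-type indium allylation (γ-attack through a closed chair) then lactonisation, in which the substituent cis to the CH2–In terminus gives the 6,7-syn adduct (hence the cis lactone) and attack on the Felkin–Anh face of the α-alkoxy aldehyde gives the anti relation to the dioxolane, the matched pairing that sets C6 and C7.

**Step 4**
Reactants: 7 cis-lactone acetonide
Product: 8 (2R,3S)-3-(dimethoxymethyl)-4-methylidene-5-oxooxolane-2-carbaldehyde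
Conditions: H5IO6 (1.3 equiv), EtOAc, 0 → 23 °C, 1 h
Reagents that add atoms: none
Why: Periodic acid hydrolyses the terminal isopropylidene ketal (far more labile than the aldehyde dimethyl acetal) and cleaves the freed 1,2-diol in the same pot (Malaprade glycol cleavage), with the C6 oxygen safe inside the lactone and no stereocentre touched.

**Step 5**
Reactants: 9 2-methylcyclohex-2-en-1-one
Product: 11 2,6-dimethylcyclohex-2-en-1-one (racemic), via lithium dienolate 10 (not isolated)
Conditions: LiN(iPr)2 (1.05 equiv), THF, −78 °C; MeI (1.5 equiv), −78 → 0 °C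
Reagents that add atoms: iodomethane, CI
Why: Kinetic α′-deprotonation gives the cross-conjugated dienolate, which is C-methylated (enolate alkylation), and the racemic new centre is made planar again in step 6.

**Step 6**
Reactants: 11 2,6-dimethylcyclohex-2-en-1-one; 8 lactone aldehyde
Product: 14 (S)-[(1R)-1,3-dimethyl-2-oxocyclohex-3-en-1-yl][(2R,3S)-3-(dimethoxymethyl)-4-methylidene-5-oxooxolan-2-yl]methyl methanesulfonate (4R,5S,6R,7S), via lithium dienolate 12 (not isolated), via lithium aldolate 13 (not isolated)
Conditions: 11 (1.2 equiv), LiN(iPr)2 (1.25 equiv), THF, −78 °C; 8, −78 °C, 15 min; MsCl (3 equiv), −78 → −20 °C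
Reagents that add atoms: methanesulfonyl chloride, CS(=O)(=O)Cl
Why: Lithium aldol addition through a Zimmerman–Traxler chair then in situ O-sulfonylation, in which the ring-locked E(O)-enolate puts C3 anti to the new C5–O bond (4R with 5S), the polar Felkin–Anh face of the α-acyloxy aldehyde gives the 5,6-anti relation, 1,2-addition at −78 °C outruns Michael addition to the lactone, and cold trapping blocks retro-aldol and translactonisation.

**Step 7**
Reactants: 14 keto mesylate acetal
Product: 15 (S)-[(1R)-1,3-dimethyl-2-oxocyclohex-3-en-1-yl][(2R,3S)-3-formyl-4-methylidene-5-oxooxolan-2-yl]methyl methanesulfonate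
Conditions: TFA–H2O 1:1, CHCl3 (two phases), 0 °C, 1–2 h; cold aq. NaHCO3; used at once
Reagents that add atoms: water, O
Why: Acid-catalysed acetal hydrolysis to which the neopentyl-type mesylate (no hydrogen on C4), the enone and the lactone are inert, with short cold contact keeping the β,γ-unsaturated aldehyde from isomerising so that C7 is kept.

**Step 8**
Reactants: 15 keto aldehyde mesylate
Product: 17 (3aR,4R,6Z,10Z,11aS)-4-hydroxy-6,10-dimethyl-3-methylidene-3,3a,4,8,9,11a-hexahydrocyclodeca[b]furan-2,5-dione (6S,7R,8R), via samarium diolate 16 (not isolated)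
Conditions: SmI2 (0.1 M in THF, 2.2 equiv, added over 30 min until the blue colour holds), THF (0.01 M), −78 °C; dry air to discharge the excess; −78 → 23 °C, 2 h; pH 7 phosphate buffer
Reagents that add atoms: none
Why: Proposed new method: two single-electron transfers from SmI2 join aldehyde carbon C8 to enone carbonyl carbon C9 through a ketyl chelated to trivalent samarium in a six-membered chair (both oxygens on the metal, hence the cis-diolate and 8R, with C11 and O8 equatorial), giving cis-decalin 16 in which the C9–O(−) lone pair, the C4–C9 bond and the equatorial C5–OMs bond are antiperiplanar, so a concerted Grob fragmentation opens ring B/ring A to the ten-membered ring with C9=O, with C3 (axial on ring A) and C6 ending cis (4Z) and the 1(10)Z enone inherited from the cyclohexenone; the closest known reaction types are the SmI2 keto-aldehyde pinacol cyclisation and the sequential SmI2 Barbier cyclisation/Grob fragmentation of iodoalkyl keto mesylates, whereas a ketyl-triggered version that delivers an α-hydroxy enone has not been shown.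

**Step 9**
Reactants: 18 angelic acid, (Z)-2-methylbut-2-enoic acid
Product: 19 (Z)-2-methylbut-2-en-1-ol
Conditions: LiAlH4 (1.2 equiv), Et2O, 0 → 23 °C
Reagents that add atoms: none
Why: Hydride reduction of the acid to the allylic alcohol, which proceeds 1,2 only and leaves the Z geometry untouched.

**Step 10**
Reactants: 19 (Z)-2-methylbut-2-en-1-ol
Product: 20 [(2R,3S)-2,3-dimethyloxiran-2-yl]methanol
Conditions: Ti(OiPr)4 (10 mol %), D-(−)-diisopropyl tartrate (12 mol %), t-BuOOH (2 equiv), 4 Å MS, CH2Cl2, −20 °C
Reagents that add atoms: tert-butyl hydroperoxide, CC(C)(C)OO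
Why: Katsuki–Sharpless asymmetric epoxidation, in which the D-(−)-tartrate catalyst delivers oxygen to the face that gives 2R (mirror of the 2S sense of L-(+)-tartrate) and the syn addition carries the Z geometry into the cis CH2OH/CH3 relation (3S).

**Step 11**
Reactants: 20 epoxy alcohol
Product: 21 (2S,3S)-2,3-dimethyloxirane-2-carboxylic acid
Conditions: TEMPO (20 mol %), PhI(OAc)2 (2.2 equiv), MeCN–pH 7 buffer 1:1, 0 → 23 °C
Reagents that add atoms: water, O
Why: Oxoammonium (TEMPO) oxidation of the primary alcohol through the aldehyde hydrate to the acid, mild enough for the epoxide, with both centres kept (the letter at C2 changes by priority only).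

**Step 12**
Reactants: 21 (2S,3S)-epoxyangelic acid; 17 ten-membered hydroxy ketone
Product: 23 target, (3aS,4R,6Z,10Z,11aS)-6,10-dimethyl-3-methylidene-2,5-dioxo-2,3,3a,4,5,8,9,11a-octahydrocyclodeca[b]furan-4-yl (2S,3S)-2,3-dimethyloxirane-2-carboxylate, via mixed anhydride 22 (not isolated)
Conditions: 21 (1.5 equiv), 2,4,6-Cl3C6H2COCl (1.5 equiv), Et3N (3 equiv), PhMe, 23 °C, 1 h; then 17, DMAP (2 equiv), 0 → 23 °C
Reagents that add atoms: none
Why: Yamaguchi esterification, in which the acylpyridinium from the mixed anhydride acylates the hindered C8 carbinol with retention, the quaternary α-carbon of the acid cannot epimerise, and the minor diastereomer from incomplete ee of 20 is removed by chromatography.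

**Compound list**
1 | 2,2-dimethoxyacetaldehyde | O=CC(OC)OC | starting material
2 | methyl acrylate | C=CC(=O)OC | starting material
3 | methyl 3-hydroxy-4,4-dimethoxy-2-methylidenebutanoate (racemic) | COC(OC)C(O)C(=C)C(=O)OC | intermediate
4 | methyl (Z)-2-(bromomethyl)-4,4-dimethoxybut-2-enoate | COC(OC)/C=C(\CBr)C(=O)OC | intermediate
5 | (4S)-2,2-dimethyl-1,3-dioxolane-4-carbaldehyde ((S)-glyceraldehyde with its isopropylidene protecting group) | O=C[C@@H]1COC(C)(C)O1 | starting material
6 | methyl (3S,4R)-3-(dimethoxymethyl)-4-[(4S)-2,2-dimethyl-1,3-dioxolan-4-yl]-4-hydroxy-2-methylidenebutanoate | C=C(C(=O)OC)[C@H](C(OC)OC)[C@@H](O)[C@@H]1COC(C)(C)O1 | intermediate (not isolated)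
7 | (4S,5R)-4-(dimethoxymethyl)-5-[(4S)-2,2-dimethyl-1,3-dioxolan-4-yl]-3-methylideneoxolan-2-one | C=C1C(=O)O[C@@H]([C@@H]2COC(C)(C)O2)[C@H]1C(OC)OC | intermediate
8 | (2R,3S)-3-(dimethoxymethyl)-4-methylidene-5-oxooxolane-2-carbaldehyde | C=C1C(=O)O[C@@H](C=O)[C@H]1C(OC)OC | intermediate
9 | 2-methylcyclohex-2-en-1-one | CC1=CCCCC1=O | starting material
10 | lithium 6-methylcyclohexa-1,5-dien-1-olate | [Li+].[O-]C1=CCCC=C1C | intermediate (not isolated)
11 | 2,6-dimethylcyclohex-2-en-1-one (racemic) | CC1CCC=C(C)C1=O | intermediate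
12 | lithium 2,6-dimethylcyclohexa-1,5-dien-1-olate | [Li+].[O-]C1=C(C)CCC=C1C | intermediate (not isolated)
13 | lithium aldolate (4R,5S,6R,7S), the C5 alkoxide of 14 | O=C1C(C)=CCC[C@]1(C)[C@H]([O-])[C@@H]2OC(=O)C(=C)[C@@H]2C(OC)OC.[Li+] | intermediate (not isolated)
14 | keto mesylate acetal (4R,5S,6R,7S) | O=C1C(C)=CCC[C@]1(C)[C@H](OS(C)(=O)=O)[C@@H]2OC(=O)C(=C)[C@@H]2C(OC)OC | intermediate
15 | keto aldehyde mesylate (4R,5S,6R,7S) | O=C1C(C)=CCC[C@]1(C)[C@H](OS(C)(=O)=O)[C@@H]2OC(=O)C(=C)[C@@H]2C=O | intermediate
16 | cis-decalin 8,9-cis-diolate of trivalent samarium (4R,5S,6R,7R,8R,9S): angular C4 methyl and C9 oxygen cis, C5 mesylate equatorial on ring A, cis-fused lactone | C[C@]12CCC=C(C)[C@@]1([O-])[C@H]([O-])[C@H]3C(=C)C(=O)O[C@H]3[C@H]2OS(C)(=O)=O.[Sm+3].[Sm+3].[I-].[I-].[I-].[I-] | intermediate (not isolated)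
17 | ten-membered 8-hydroxy-9-oxo-1(10)Z,4Z-dien-12,6-olide (6S,7R,8R) | C=C1C(=O)O[C@H]2/C=C(/C)CC/C=C(/C)C(=O)[C@H](O)[C@@H]12 | intermediate
18 | angelic acid | C/C=C(/C)C(=O)O | starting material
19 | (Z)-2-methylbut-2-en-1-ol | C/C=C(/C)CO | intermediate
20 | [(2R,3S)-2,3-dimethyloxiran-2-yl]methanol | OC[C@@]1(C)O[C@H]1C | intermediate
21 | (2S,3S)-2,3-dimethyloxirane-2-carboxylic acid | OC(=O)[C@@]1(C)O[C@H]1C | intermediate
22 | (2S,3S)-2,3-dimethyloxirane-2-carboxylic 2,4,6-trichlorobenzoic anhydride | O=C(OC(=O)[C@@]1(C)O[C@H]1C)c1c(Cl)cc(Cl)cc1Cl | intermediate (not isolated)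
23 | CNP0183761.1 | C=C1C(=O)O[C@H]2/C=C(/C)CC/C=C(/C)C(=O)[C@H](OC(=O)[C@@]3(C)O[C@H]3C)[C@@H]12 | target

**Totals**
- Total step count: 12.
- Longest linear sequence: 8 (steps 1, 2, 3, 4, 6, 7, 8, 12).

**The three steps most likely to fail**

Step 8 is the new pinacol/Grob ring expansion. The risks are over-reduction of the α-hydroxy enone or of the α-methylene lactone by SmI2, a slow closure on the hindered C9 carbonyl, and a sluggish fragmentation of the trivalent samarium alkoxide. The fallback uses known chemistry, sets out from 15 and comes back at 17. It brings C8 in as a plain carbon nucleophile and oxidises it afterwards. NaBH(OAc)3 reduces only the aldehyde of 15 to primary alcohol F11. I2/PPh3/imidazole then gives iodide F12. The known sequential Barbier cyclisation/Grob fragmentation (SmI2, catalytic NiI2, THF) gives 8-deoxy ketone F13. Kinetic α′-enolisation with KN(SiMe3)2 at −78 °C and hydroxylation with 2-(phenylsulfonyl)-3-phenyloxaziridine gives 17, which is separated from any C8 epimer by chromatography.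

Step 6 builds a quaternary centre by aldol addition, relies on the simple diastereoselection at C4/C5 that fixes the 4Z geometry, and mesylates a neopentyl-type alkoxide in the cold. The fallback leaves the basic aldolate manifold for a Lewis-acid Mukaiyama aldol with stepwise activation; it sets out from 11 (with 8) and comes back at 14. Compound 11 is converted through 12 with Me3SiCl into silyl dienol ether F1. BF3·OEt2 at −78 °C joins F1 to 8 through an open, irreversible transition state on the polar Felkin–Anh face. No free alkoxide is present, so retro-aldol, oxa-Michael addition and translactonisation are avoided. Work-up gives free aldol F2. Its diastereomers are separated, and MsCl/Et3N turns the right one into 14.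

Step 7 hydrolyses a deactivated acetal with acid and gives an aldehyde whose C7–H is allylic, so the alkene may move into conjugation and C7 may be lost. The fallback carries C8 at the alcohol level and reaches the aldehyde by a neutral oxidation; it sets out from 2, comes back at 15 and costs one extra step.
- Bought (tert-butyldimethylsilyloxy)acetaldehyde F3 and 2 are taken through the operations of steps 1 to 4 and 6.
- These give in turn Baylis–Hillman adduct F4, allyl bromide F5, hydroxy ester F6 (not isolated), lactone F7, lactone aldehyde F8, lithium aldolate F9 (not isolated) and mesylate F10.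
- HF·pyridine then frees primary alcohol F11.
- Dess–Martin periodinane buffered with NaHCO3 gives 15 without acid or base.

**Further compounds**
F1 | step 6 | [(2,6-dimethylcyclohexa-1,5-dien-1-yl)oxy]trimethylsilane | C[Si](C)(C)OC1=C(C)CCC=C1C
F2 | step 6 | free aldol, C5 alcohol of 14 (4R,5S,6R,7S) | O=C1C(C)=CCC[C@]1(C)[C@H](O)[C@@H]2OC(=O)C(=C)[C@@H]2C(OC)OC
F3 | step 7 | (tert-butyldimethylsilyloxy)acetaldehyde (bought) | O=CCO[Si](C)(C)C(C)(C)C
F4 | step 7 | methyl 4-[(tert-butyldimethylsilyl)oxy]-3-hydroxy-2-methylidenebutanoate (racemic) | COC(=O)C(=C)C(O)CO[Si](C)(C)C(C)(C)C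
F5 | step 7 | methyl (Z)-2-(bromomethyl)-4-[(tert-butyldimethylsilyl)oxy]but-2-enoate | CC(C)(C)[Si](C)(C)OC/C=C(\CBr)C(=O)OC
F6 | step 7 | silyl ether analogue of 6 (CH2OTBS in place of CH(OMe)2, same spatial arrangement) | C=C(C(=O)OC)[C@H](CO[Si](C)(C)C(C)(C)C)[C@@H](O)[C@@H]1COC(C)(C)O1
F7 | step 7 | silyl ether analogue of 7 | C=C1C(=O)O[C@@H]([C@@H]2COC(C)(C)O2)[C@H]1CO[Si](C)(C)C(C)(C)C
F8 | step 7 | silyl ether analogue of 8 | C=C1C(=O)O[C@@H](C=O)[C@H]1CO[Si](C)(C)C(C)(C)C
F9 | step 7 | silyl ether analogue of 13 | O=C1C(C)=CCC[C@]1(C)[C@H]([O-])[C@@H]2OC(=O)C(=C)[C@@H]2CO[Si](C)(C)C(C)(C)C.[Li+]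
F10 | step 7 | silyl ether analogue of 14 | O=C1C(C)=CCC[C@]1(C)[C@H](OS(C)(=O)=O)[C@@H]2OC(=O)C(=C)[C@@H]2CO[Si](C)(C)C(C)(C)C
F11 | step 7 | primary alcohol, C8 carbinol of 15 | O=C1C(C)=CCC[C@]1(C)[C@H](OS(C)(=O)=O)[C@@H]2OC(=O)C(=C)[C@@H]2CO
F12 | step 8 | primary iodide, C8 iodide of F11 | O=C1C(C)=CCC[C@]1(C)[C@H](OS(C)(=O)=O)[C@@H]2OC(=O)C(=C)[C@@H]2CI
F13 | step 8 | 8-deoxy ketone, 9-oxo-1(10)Z,4Z-dien-12,6-olide | C=C1C(=O)O[C@H]2/C=C(/C)CC/C=C(/C)C(=O)C[C@@H]12
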